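The plan turns on making the C5–C10 bond of ring B by a sigmatropic shift. In the target, C10 is fully substituted, its hydroxymethyl carbon C14 stands on the same face as the oxygens on C1 and C2 and opposite H5, and the ring B alkene C3=C4 adjoins C5. This is what results if C14 was once a lactone carbonyl bound through oxygen to C3. A single Ireland–Claisen ring contraction thus builds ring B, creates C10 and C5 with transfer of chirality from C3, and leaves a vinyl group for ring A. Its precursor is an α-ethylidene δ-lactone bearing the ribose-derived cis-acetonide and an (E)-alkenyl group at C3.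

Key step: step 11

Remark: eudesmane numbering is used (ring B = C1–C5 and C10, ring A = C5–C10, C14 = the carbon on C10, C7 carries the isopropenyl group); β means the face of the bicycle that carries C14, α the opposite face.

Step 1
Reactants: 1 pent-3-yn-1-ol
Product: 2 tert-butyl(pent-3-yn-1-yloxy)diphenylsilane
Conditions: t-BuPh2SiCl, imidazole, CH2Cl2, rt
Reagents that add atoms: tert-butyl(chloro)diphenylsilane, CC(C)(C)[Si](Cl)(c1ccccc1)c1ccccc1
Why: Imidazole-promoted silyl ether formation on a primary alcohol should be clean, and this robust ether is expected to last until the fluoride cleavage in step 15.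

Step 2
Reactants: 2 tert-butyl(pent-3-yn-1-yloxy)diphenylsilane
Product: 4 (E)-tert-butyl[(4-iodopent-3-en-1-yl)oxy]diphenylsilane (C4–C7 fragment), via alkenylzirconocene chloride 3 (not isolated)
Conditions: Cp2Zr(H)Cl (excess), THF, 50 °C; then I2, 0 °C
Reagents that add atoms: iodine, [I][I]
Why: Hydrozirconation–iodination: syn addition of Zr–H and equilibration with excess Cp2Zr(H)Cl should place zirconium on the methyl-bearing carbon, and iodinolysis with retention should give the (E)-iodide.

Step 3
Reactants: 5 2-deoxy-L-ribose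
Product: 6 3,4-O-isopropylidene-2-deoxy-L-ribopyranose (both anomers)
Conditions: 2-methoxypropene, PPTS (cat.), DMF, 0 °C
Reagents that add atoms: 2-methoxypropene, COC(C)=C
Why: Acid-catalysed acetonide formation should engage the cis-3,4-diol of the pyranose form, the only hydroxyl pair that can close a five-membered acetal, and the two carbinol centres (later C1 and C2) are bought with the sugar.

Step 4
Reactants: 6 3,4-O-isopropylidene-2-deoxy-L-ribopyranose
Product: 7 3,4-O-isopropylidene-2-deoxy-L-ribono-1,5-lactone
Conditions: PhI(OAc)2, TEMPO (cat.), CH2Cl2, rt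
Reagents that add atoms: none
Why: Oxoammonium-mediated oxidation of a lactol to the lactone should proceed under near-neutral conditions that the acetonide tolerates.

Step 5
Reactants: 7 3,4-O-isopropylidene-2-deoxy-L-ribono-1,5-lactone
Product: 8 5-hydroxy Weinreb amide (N-methoxy-N-methyl amide of 3,4-O-isopropylidene-2-deoxy-L-ribonic acid)
Conditions: MeNH(OMe)·HCl, Me3Al, CH2Cl2, 0 °C to rt
Reagents that add atoms: N,O-dimethylhydroxylamine hydrochloride, CNOC.Cl
Why: Aluminium amide aminolysis of a lactone (Weinreb amide formation) should open the ring irreversibly and free the primary hydroxyl on the carbon that becomes C3.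

Step 6
Reactants: 8 5-hydroxy Weinreb amide
Product: 9 Weinreb amide aldehyde (sugar C5 oxidised to CHO; this carbon is C3 of the target)
Conditions: DMP, pyridine, CH2Cl2, 0 °C to rt
Reagents that add atoms: none
Why: Buffered Dess–Martin oxidation should give the α-alkoxy aldehyde without epimerising the adjacent dioxolane carbon or relactonising the amide, and the aldehyde would be used at once.

Step 7
Reactants: 9 Weinreb amide aldehyde; 4 (E)-alkenyl iodide
Product: 11 (E)-allylic alcohol with the C3 carbinol anti to O2, via alkenylchromium dichloride 10 (not isolated)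
Conditions: CrCl2 (excess), NiCl2 (cat.), DMSO, rt
Reagents that add atoms: none
Why: Nozaki–Hiyama–Kishi coupling: the alkenylchromium reagent should add only to the aldehyde with retention of the (E)-geometry, and Felkin–Anh attack anti to the C2–O bond of the cis-substituted dioxolane should set C3 anti to O2.

Step 8
Reactants: 11 (E)-allylic alcohol
Product: 12 6-alkenyl δ-lactone C14(=O)–O–C3 (1β,2β-acetonide; alkenyl group on the opposite face)
Conditions: CSA (1.1 equiv.), CH2Cl2, rt
Reagents that add atoms: none
Why: Acid-promoted lactonisation of the δ-hydroxy Weinreb amide, driven by protonation of the released amine, should close the δ-lactone without touching the C3 configuration.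

Step 9
Reactants: 12 6-alkenyl δ-lactone; 13 acetaldehyde
Product: 15 α-(1-hydroxyethyl) δ-lactone (isomer mixture at C9 and C10), via lithium lactone enolate 14 (not isolated)
Conditions: LiN(i-Pr)2, THF, −78 °C; then MeCHO, −78 °C; aq. NH4Cl
Reagents that add atoms: none
Why: Aldol addition of a lactone enolate that is formed and consumed at −78 °C, so that O1 should not be lost by β-elimination; the two new centres are erased in step 10.

Step 10
Reactants: 15 α-(1-hydroxyethyl) δ-lactone
Product: 17 (E)-α-ethylidene δ-lactone, via secondary mesylate 16 (not isolated)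
Conditions: MsCl, Et3N, CH2Cl2, 0 °C; then DBU, rt
Reagents that add atoms: none
Why: Mesylation followed by E1cB elimination should give the conjugated ethylidene lactone, mainly as the (E)-isomer, and either geometry would lead to the same dienolate in step 11.

Step 11
Reactants: 17 (E)-α-ethylidene δ-lactone
Product: 20 ring B acid with quaternary C10 (carboxyl C14 β; vinyl α; H5 α), via cyclic silyl dienol ether 18 (not isolated), via trimethylsilyl ester 19 (not isolated)
Conditions: Me3SiCl, LiN(i-Pr)2, THF/DMPU, −78 °C; then rt to 65 °C; aq. citric acid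
Reagents that add atoms: none
Why: Ireland–Claisen rearrangement of a lactone-derived silyl ketene acetal: γ-deprotonation of the ethylidene group with Me3SiCl present gives the cyclic silyl dienol ether 18, trapped on oxygen before O1 can leave by β-elimination, and on warming the unit C10=C14–O–C3–C4=C5 undergoes a concerted suprafacial [3,3] shift that makes C5–C10, breaks C3–O and moves the alkene to C3=C4. The closest known reactions are the ring contraction of alkenyl-substituted lactone silyl ketene acetals to cycloalkene carboxylic acids and the Claisen rearrangement of ester dienolates. Ring B (C10–C1–C2–C3–C4–C5) closes by this pericyclic six-to-six contraction, which must run through a boat-shaped transition state because C10 and C3 stay linked by the C1–C2 bridge. C10 is controlled by the ring-fixed ketene acetal and by the alkenyl group lying trans to O1/O2 on the lactone, so that C5 bonds on the face away from the acetonide and the former ring carbon C14 ends β, cis to O1 and O2, with the vinyl group α; C5 is controlled by the (E)-alkene, which in the boat turns H5 toward the C1–C2 bridge and C6 outward, so that H5 ends α, trans to C14. The step needs complete transfer of the C3 configuration to C5 and C10 and clean O-silylation of the dienolate, which the single possible ketene acetal geometry, the cis-acetonide (it holds C1–C2 eclipsed and so favours the boat) and silylation in situ at −78 °C should secure.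

Step 12
Reactants: 20 ring B acid
Product: 21 C14 primary alcohol
Conditions: LiAlH4, THF, 0 °C to rt
Reagents that add atoms: none
Why: Hydride reduction of the carboxylic acid should give the neopentyl alcohol, while alkenes, acetonide and the silyl ether are inert to LiAlH4 at this temperature.

Step 13
Reactants: 21 C14 primary alcohol
Product: 22 C14 PMB ether
Conditions: NaH, PMBCl, Bu4NI (cat.), THF/DMF, 0 °C to rt
Reagents that add atoms: 4-methoxybenzyl chloride, COc1ccc(CCl)cc1
Why: Williamson etherification of the primary alkoxide should install the one protecting group that C14 keeps until the last step, which saves a later exchange of protecting groups.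

Step 14
Reactants: 22 C14 PMB ether
Product: 23 C9 methyl ketone
Conditions: PdCl2 (cat.), CuCl, O2, DMF/H2O, rt
Reagents that add atoms: water, O
Why: Tsuji–Wacker oxidation: divalent palladium should activate only the monosubstituted vinyl group, water adding in the Markovnikov sense to give the methyl ketone, while the trisubstituted ring alkene stays untouched.

Step 15
Reactants: 23 C9 methyl ketone
Product: 24 C7 primary alcohol
Conditions: Bu4NF, THF, 0 °C to rt
Reagents that add atoms: none
Why: Fluoride cleavage of the primary silyl ether should be selective, since the PMB ether and acetonide are inert and the ketone cannot eliminate its β-oxygens because C10 bears no hydrogen.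

Step 16
Reactants: 24 C7 primary alcohol
Product: 25 C9-keto C7-aldehyde
Conditions: DMP, pyridine, CH2Cl2, 0 °C to rt
Reagents that add atoms: none
Why: Dess–Martin oxidation of the primary alcohol should stop at the aldehyde under non-enolising conditions.

Step 17
Reactants: 25 C9-keto C7-aldehyde
Product: 27 trans-fused bicyclic enone (C7=C8–C9=O), via ring A aldol 26 (not isolated)
Conditions: KOH, MeOH, 0 °C to rt
Reagents that add atoms: none
Why: Intramolecular aldol condensation: only the methyl ketone enolate (C8) can reach the C7 aldehyde through a six-membered ring (6-enolendo-exo-trig closure of ring A), dehydration gives the enone, and the trans ring fusion follows from the configurations already fixed at C5 and C10.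

Step 18
Reactants: 27 trans-fused bicyclic enone; 28 isopropenylmagnesium bromide
Product: 30 7α-isopropenyl C9 ketone, via bromomagnesium enolate 29 (not isolated)
Conditions: CuBr·SMe2 (cat.), THF, −78 to −30 °C; aq. NH4Cl
Reagents that add atoms: none
Why: Copper-catalysed conjugate addition: stereoelectronically preferred axial attack at C7 through a chair-like enolate, on the α face anti to the C4–C5 bond and away from the axial C14 group, should set C7 with the isopropenyl group α.

Step 19
Reactants: 30 7α-isopropenyl C9 ketone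
Product: 31 9α-alcohol (C14 PMB ether of the 9,14-diol acetonide)
Conditions: LiBH(s-Bu)3, THF, −78 to 0 °C; aq. NH4Cl
Reagents that add atoms: none
Why: Bulky trialkylborohydride reduction: hydride should arrive along the equatorial trajectory on the β face because the axial path on the α face is blocked by the axial C7 isopropenyl group (as with 3-axially substituted cyclohexanones), which gives the axial 9α-alcohol.

Step 20
Reactants: 31 9α-alcohol
Product: 32 9α-acetate
Conditions: Ac2O, DMAP, Et3N, CH2Cl2, rt to 40 °C
Reagents that add atoms: acetic anhydride, CC(=O)OC(C)=O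
Why: DMAP-catalysed acetylation should esterify the only free hydroxyl, hindered as it is, without affecting any stereocentre.

Step 21
Reactants: 32 9α-acetate
Product: 33 9α-acetoxy 1β,2β-diol
Conditions: AcOH/H2O (4:1), 45 °C
Reagents that add atoms: none
Why: Mild acid hydrolysis of the isopropylidene acetal should free the cis-diol, while the PMB ether, the acetate and both alkenes tolerate aqueous acetic acid.

Step 22
Reactants: 33 9α-acetoxy 1β,2β-diol
Product: 35 2β,9α-diacetate with free 1β-hydroxyl, via cyclic orthoacetate 34 (not isolated)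
Conditions: MeC(OMe)3, CSA (cat.), CH2Cl2, rt; then AcOH/H2O, rt
Reagents that add atoms: trimethyl orthoacetate, COC(C)(OC)OC
Why: Cyclic orthoester formation on the cis-diol and mild acid hydrolysis, which under stereoelectronic control should open to the ester on the pseudoaxial oxygen (allylic O2) and leave the equatorial 1-hydroxyl free.

Step 23
Reactants: 35 2β,9α-diacetate with free 1β-hydroxyl; 36 tiglic acid
Product: 38 14-O-PMB ether of the target, via tigloyl mixed anhydride 37 (not isolated)
Conditions: 2,4,6-Cl3C6H2COCl, Et3N, toluene, rt; then 35, DMAP, 60 °C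
Reagents that add atoms: none
Why: Yamaguchi esterification: DMAP should attack the mixed anhydride at the less hindered tigloyl carbonyl and pass the acyl group to the hindered 1-hydroxyl, the (E)-geometry of the ester coming unchanged from tiglic acid.

Step 24
Reactants: 38 14-O-PMB ether of the target
Product: 39 target CNP0267061.1
Conditions: DDQ, CH2Cl2/pH 7 buffer, 0 °C to rt
Reagents that add atoms: none
Why: Oxidative PMB ether cleavage (electron transfer to DDQ, hydrolysis of the benzylic oxocarbenium ion) should free the C14 hydroxyl under neutral conditions that leave the three esters and both alkenes alone and give no base to move acyl groups to O14.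

Compound list
1 | pent-3-yn-1-ol | CC#CCCO | starting material
2 | tert-butyl(pent-3-yn-1-yloxy)diphenylsilane | CC#CCCO[Si](c1ccccc1)(c1ccccc1)C(C)(C)C | intermediate
3 | (E)-alkenylzirconocene chloride from 2, Zr on the methyl-bearing carbon (not isolated) | Cl[Zr](C1C=CC=C1)(C1C=CC=C1)/C(C)=C/CCO[Si](c1ccccc1)(c1ccccc1)C(C)(C)C | intermediate
4 | (E)-tert-butyl[(4-iodopent-3-en-1-yl)oxy]diphenylsilane | I/C(C)=C/CCO[Si](c1ccccc1)(c1ccccc1)C(C)(C)C | intermediate
5 | 2-deoxy-L-ribose | O=CC[C@@H](O)[C@@H](O)CO | starting material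
6 | 3,4-O-isopropylidene-2-deoxy-L-ribopyranose (both anomers) | OC1C[C@H]2OC(C)(C)O[C@H]2CO1 | intermediate
7 | 3,4-O-isopropylidene-2-deoxy-L-ribono-1,5-lactone | O=C1C[C@H]2OC(C)(C)O[C@H]2CO1 | intermediate
8 | 5-hydroxy Weinreb amide of 3,4-O-isopropylidene-2-deoxy-L-ribonic acid | CON(C)C(=O)C[C@H]1OC(C)(C)O[C@H]1CO | intermediate
9 | Weinreb amide aldehyde (cis-dioxolane, CHO = future C3) | CON(C)C(=O)C[C@H]1OC(C)(C)O[C@H]1C=O | intermediate
10 | (E)-alkenylchromium dichloride from 4 (not isolated) | Cl[Cr](Cl)/C(C)=C/CCO[Si](c1ccccc1)(c1ccccc1)C(C)(C)C | intermediate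
11 | (E)-allylic alcohol, C3 carbinol anti to O2 | CON(C)C(=O)C[C@H]1OC(C)(C)O[C@H]1[C@@H](O)/C(C)=C/CCO[Si](c1ccccc1)(c1ccccc1)C(C)(C)C | intermediate
12 | 6-alkenyl δ-lactone, alkenyl trans to the acetonide oxygens | C1C(=O)O[C@@H](/C(C)=C/CCO[Si](c3ccccc3)(c3ccccc3)C(C)(C)C)[C@@H]2OC(C)(C)O[C@H]12 | intermediate
13 | acetaldehyde | CC=O | starting material
14 | lithium enolate of lactone 12 (not isolated) | C1=C(O[Li])O[C@@H](/C(C)=C/CCO[Si](c3ccccc3)(c3ccccc3)C(C)(C)C)[C@@H]2OC(C)(C)O[C@H]12 | intermediate
15 | α-(1-hydroxyethyl) δ-lactone, isomer mixture at C9 and C10 | CC(O)C1C(=O)O[C@@H](/C(C)=C/CCO[Si](c3ccccc3)(c3ccccc3)C(C)(C)C)[C@@H]2OC(C)(C)O[C@H]12 | intermediate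
16 | mesylate of 15 (not isolated) | CC(OS(C)(=O)=O)C1C(=O)O[C@@H](/C(C)=C/CCO[Si](c3ccccc3)(c3ccccc3)C(C)(C)C)[C@@H]2OC(C)(C)O[C@H]12 | intermediate
17 | (E)-α-ethylidene δ-lactone | C/C=C1/C(=O)O[C@@H](/C(C)=C/CCO[Si](c3ccccc3)(c3ccccc3)C(C)(C)C)[C@@H]2OC(C)(C)O[C@H]12 | intermediate
18 | cyclic trimethylsilyl dienol ether (ring ketene acetal bearing a vinyl group on C10; not isolated) | C=CC1=C(O[Si](C)(C)C)O[C@@H](/C(C)=C/CCO[Si](c3ccccc3)(c3ccccc3)C(C)(C)C)[C@@H]2OC(C)(C)O[C@H]12 | intermediate
19 | trimethylsilyl ester of acid 20 (not isolated) | C=C[C@@]1(C(=O)O[Si](C)(C)C)[C@H](CCO[Si](c3ccccc3)(c3ccccc3)C(C)(C)C)C(C)=C[C@@H]2OC(C)(C)O[C@H]12 | intermediate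
20 | ring B acid: C10 quaternary (CO2H β, vinyl α), H5 α, C3=C4, 1β,2β-acetonide | C=C[C@@]1(C(=O)O)[C@H](CCO[Si](c3ccccc3)(c3ccccc3)C(C)(C)C)C(C)=C[C@@H]2OC(C)(C)O[C@H]12 | intermediate
21 | C14 primary alcohol | C=C[C@@]1(CO)[C@H](CCO[Si](c3ccccc3)(c3ccccc3)C(C)(C)C)C(C)=C[C@@H]2OC(C)(C)O[C@H]12 | intermediate
22 | C14 PMB ether | C=C[C@@]1(COCc3ccc(OC)cc3)[C@H](CCO[Si](c4ccccc4)(c4ccccc4)C(C)(C)C)C(C)=C[C@@H]2OC(C)(C)O[C@H]12 | intermediate
23 | C9 methyl ketone | CC(=O)[C@@]1(COCc3ccc(OC)cc3)[C@H](CCO[Si](c4ccccc4)(c4ccccc4)C(C)(C)C)C(C)=C[C@@H]2OC(C)(C)O[C@H]12 | intermediate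
24 | C7 primary alcohol | CC(=O)[C@@]1(COCc3ccc(OC)cc3)[C@H](CCO)C(C)=C[C@@H]2OC(C)(C)O[C@H]12 | intermediate
25 | C9-keto C7-aldehyde | CC(=O)[C@@]1(COCc3ccc(OC)cc3)[C@H](CC=O)C(C)=C[C@@H]2OC(C)(C)O[C@H]12 | intermediate
26 | ring A aldol (7-hydroxy-9-ketone, C7 epimers; not isolated) | OC1CC(=O)[C@@]2(COCc3ccc(OC)cc3)[C@H](C1)C(C)=C[C@@H]3OC(C)(C)O[C@H]23 | intermediate
27 | trans-fused bicyclic enone | C1=CC(=O)[C@@]2(COCc3ccc(OC)cc3)[C@H](C1)C(C)=C[C@@H]3OC(C)(C)O[C@H]23 | intermediate
28 | isopropenylmagnesium bromide | C=C(C)[Mg]Br | starting material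
29 | bromomagnesium enolate of 30 (not isolated) | C=C(C)[C@@H]1C=C(O[Mg]Br)[C@@]2(COCc3ccc(OC)cc3)[C@H](C1)C(C)=C[C@@H]3OC(C)(C)O[C@H]23 | intermediate
30 | 7α-isopropenyl C9 ketone | C=C(C)[C@@H]1CC(=O)[C@@]2(COCc3ccc(OC)cc3)[C@H](C1)C(C)=C[C@@H]3OC(C)(C)O[C@H]23 | intermediate
31 | 9α-alcohol (14-O-PMB) | C=C(C)[C@@H]1C[C@H](O)[C@@]2(COCc3ccc(OC)cc3)[C@H](C1)C(C)=C[C@@H]3OC(C)(C)O[C@H]23 | intermediate
32 | 9α-acetate | C=C(C)[C@@H]1C[C@H](OC(C)=O)[C@@]2(COCc3ccc(OC)cc3)[C@H](C1)C(C)=C[C@@H]3OC(C)(C)O[C@H]23 | intermediate
33 | 9α-acetoxy 1β,2β-diol | C=C(C)[C@@H]1C[C@H](OC(C)=O)[C@@]2(COCc3ccc(OC)cc3)[C@H](C1)C(C)=C[C@H](O)[C@@H]2O | intermediate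
34 | cyclic 1,2-orthoacetate (not isolated) | C=C(C)[C@@H]1C[C@H](OC(C)=O)[C@@]2(COCc3ccc(OC)cc3)[C@H](C1)C(C)=C[C@@H]3OC(C)(OC)O[C@H]23 | intermediate
35 | 2β,9α-diacetate with free 1β-hydroxyl | C=C(C)[C@@H]1C[C@H](OC(C)=O)[C@@]2(COCc3ccc(OC)cc3)[C@H](C1)C(C)=C[C@H](OC(C)=O)[C@@H]2O | intermediate
36 | tiglic acid | C/C=C(\C)C(=O)O | starting material
37 | tiglic 2,4,6-trichlorobenzoic anhydride (not isolated) | C/C=C(\C)C(=O)OC(=O)c1c(Cl)cc(Cl)cc1Cl | intermediate
38 | 14-O-PMB ether of the target | C=C(C)[C@@H]1C[C@H](OC(C)=O)[C@@]2(COCc3ccc(OC)cc3)[C@H](C1)C(C)=C[C@H](OC(C)=O)[C@@H]2OC(=O)/C(C)=C/C | intermediate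
39 | CNP0267061.1 | C=C(C)[C@@H]1C[C@H](OC(C)=O)[C@@]2(CO)[C@H](C1)C(C)=C[C@H](OC(C)=O)[C@@H]2OC(=O)/C(C)=C/C | target

Total step count: 24. Longest linear sequence: 22 steps (steps 3–24, from 2-deoxy-L-ribose 5); the alkenyl iodide arm is 2 steps.

Steps most likely to fail

1. Step 11. Deprotonation at the γ-methyl group may lose out to conjugate addition of the amide base, the dienolate may expel O1 (opening the acetonide by β-elimination) before it is silylated, and the boat-shaped shift may be slow enough for the ketene acetal to decompose. The fallback makes the same bond from a saturated lactone, with no dienolate. It sets out from aldol adduct 15: silylation (t-BuMe2SiOTf, 2,6-lutidine) would give 9-O-silyl lactone F1. Ordinary α-deprotonation with LiN(i-Pr)2 in the presence of Me3SiCl would give the tetrasubstituted cyclic silyl ketene acetal F2, which should rearrange through the same boat to trimethylsilyl ester F3 and, after aqueous work-up, to the C10-(1-silyloxyethyl) acid F4. LiAlH4 reduction would give alcohol F5, and etherification with PMB trichloroacetimidate and La(OTf)3 (no alkoxide, hence no silyl migration) would give PMB ether F6. Removal of both silyl groups with Bu4NF would give diol F7, and oxidation of both hydroxyls with DMP would rejoin the route at keto aldehyde 25, bypassing compounds 17–24 and the Wacker oxidation.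

2. Step 19. Hydride transfer to a ketone next to quaternary C10 may be slow, and the axial C14 substituent may divert part of the reagent to the α face, eroding facial selectivity. The fallback replaces steric control by a hydroxyl-directed reduction. It sets out from ketone 30: DDQ would first remove the PMB group to give β-hydroxy ketone F8. Me4NBH(OAc)3 in MeCN/AcOH would then bind to the axial C14 hydroxyl and deliver hydride intramolecularly to the β face of C9, giving 9α,14-diol F9. Selective etherification of the primary hydroxyl with PMB trichloroacetimidate and La(OTf)3 would return to 31.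

3. Step 23. Acylation of the hindered 1-hydroxyl may be slow, and under the basic conditions the neighbouring C2 acetyl group may migrate to O1 before the tigloyl group arrives, scrambling the two esters. The fallback reverses the order of acylation and sets the regiochemistry through a tin acetal. It sets out from diol 33: Bu2SnO in refluxing toluene would give stannylene acetal F10, whose reaction with tigloyl chloride should acylate the equatorial oxygen O1 and give 1-tiglate F11. Acetylation of the remaining pseudoaxial 2-hydroxyl (Ac2O, DMAP) would return to 38, bypassing 34 and 35.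

Further compounds
F1 | step 11 | tert-butyldimethylsilyl ether of aldol adduct 15 | CC(O[Si](C)(C)C(C)(C)C)C1C(=O)O[C@@H](/C(C)=C/CCO[Si](c3ccccc3)(c3ccccc3)C(C)(C)C)[C@@H]2OC(C)(C)O[C@H]12
F2 | step 11 | cyclic trimethylsilyl ketene acetal of F1 | CC(O[Si](C)(C)C(C)(C)C)C1=C(O[Si](C)(C)C)O[C@@H](/C(C)=C/CCO[Si](c3ccccc3)(c3ccccc3)C(C)(C)C)[C@@H]2OC(C)(C)O[C@H]12
F3 | step 11 | trimethylsilyl ester of F4 | CC(O[Si](C)(C)C(C)(C)C)[C@@]1(C(=O)O[Si](C)(C)C)[C@H](CCO[Si](c3ccccc3)(c3ccccc3)C(C)(C)C)C(C)=C[C@@H]2OC(C)(C)O[C@H]12
F4 | step 11 | ring B acid with a 1-(tert-butyldimethylsilyloxy)ethyl group on C10 | CC(O[Si](C)(C)C(C)(C)C)[C@@]1(C(=O)O)[C@H](CCO[Si](c3ccccc3)(c3ccccc3)C(C)(C)C)C(C)=C[C@@H]2OC(C)(C)O[C@H]12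
F5 | step 11 | C14 alcohol from F4 | CC(O[Si](C)(C)C(C)(C)C)[C@@]1(CO)[C@H](CCO[Si](c3ccccc3)(c3ccccc3)C(C)(C)C)C(C)=C[C@@H]2OC(C)(C)O[C@H]12
F6 | step 11 | C14 PMB ether of F5 | CC(O[Si](C)(C)C(C)(C)C)[C@@]1(COCc3ccc(OC)cc3)[C@H](CCO[Si](c4ccccc4)(c4ccccc4)C(C)(C)C)C(C)=C[C@@H]2OC(C)(C)O[C@H]12
F7 | step 11 | C7,C9-diol with C14 PMB ether | CC(O)[C@@]1(COCc3ccc(OC)cc3)[C@H](CCO)C(C)=C[C@@H]2OC(C)(C)O[C@H]12
F8 | step 19 | 14-hydroxy 7α-isopropenyl C9 ketone | C=C(C)[C@@H]1CC(=O)[C@@]2(CO)[C@H](C1)C(C)=C[C@@H]3OC(C)(C)O[C@H]23
F9 | step 19 | 9α,14-diol acetonide | C=C(C)[C@@H]1C[C@H](O)[C@@]2(CO)[C@H](C1)C(C)=C[C@@H]3OC(C)(C)O[C@H]23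
F10 | step 23 | dibutylstannylene acetal of diol 33 | C=C(C)[C@@H]1C[C@H](OC(C)=O)[C@@]2(COCc3ccc(OC)cc3)[C@H](C1)C(C)=C[C@@H]3O[Sn](CCCC)(CCCC)O[C@H]23
F11 | step 23 | 1β-tiglate with free 2β-hydroxyl | C=C(C)[C@@H]1C[C@H](OC(C)=O)[C@@]2(COCc3ccc(OC)cc3)[C@H](C1)C(C)=C[C@H](O)[C@@H]2OC(=O)/C(C)=C/C
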